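**Plan**

1. Retrosynthetic cuts, in order: (a) three temporary groups are put back on the target (benzyl on the ring A phenol, bromine at isoquinoline C5', oxygen on the isoquinoline nitrogen); (b) the bond between isoquinoline C7' and isochromane C3; (c) the aryl acetal bond between C1 and the C6' oxygen; (d) in each half the pyran or pyridine ring, the aryl–alkyne bond and the aryl triflate, back to one aldehyde, 1.
2. Enabling feature: in the 2,9-dioxabicyclo[3.3.1]nonane core, isochromane C3 is both α to the ring oxygen O2 and β to the C4 acetyl group, so the 1H-isochromene precursor is a vinylogous ester that is electrophilic at C3. C1 is the labile acetal carbon of a 2-benzopyrylium ion, and isoquinoline C7' lies between the C6' oxygen and the C8' methoxy group.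
3. Forward order: pyran ring of the ring A isochromene (steps 1 to 6), pyridine ring of the isoquinoline N-oxide (steps 7 to 11), acetal exchange and closure of the 1,3-dioxine ring by the C7'–C3 bond (step 12), removal of the three helpers (step 13).
4. Stereochemistry: C1 and C3 are set together in step 12 by a chiral Brønsted acid (dynamic kinetic resolution of the aryl acetal; the tether enforces the cis relationship). C4 is set in the same step by protonation of the enol on the convex face.

Key step: step 12

Locants: the ring A part is numbered as an isochromane (C1 acetal carbon, O2, C3, C4, C4a, C5 to C8, C8a); isoquinoline locants carry a prime.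
Assumption: the enantiomer of the acid is taken to be the one that gives the (1R,3R,4S) series; the sense of induction is to be established on the first run.

**Route**

Step 1
Reactants: 1 2,4-dihydroxy-6-methoxybenzaldehyde
Product: 2 4-(benzyloxy)-2-hydroxy-6-methoxybenzaldehyde
Conditions: BnBr (1.05 equiv), K2CO3 (1.1 equiv), acetone, rt
Reagents that add atoms: benzyl bromide, BrCc1ccccc1
Why: Williamson etherification in which the C4 hydroxyl, para to the formyl group and not held in the hydrogen bond that deactivates the C2 hydroxyl, should be benzylated selectively.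

Step 2
Reactants: 2 4-(benzyloxy)-2-hydroxy-6-methoxybenzaldehyde
Product: 3 4-(benzyloxy)-6-hydroxy-2-methoxybenzene-1,3-dicarbaldehyde
Conditions: POCl3 (3 equiv), DMF, 0 to 60 °C; then aqueous NaOAc
Reagents that add atoms: N,N-dimethylformamide, CN(C)C=O; water, O
Why: Vilsmeier–Haack formylation, in which the non-coordinating chloroiminium ion should attack C5, para to the free hydroxyl and between the two ether oxygens, as is usual for 3,5-dialkoxyphenols, so that the new formyl group lies between the methoxy and benzyloxy groups.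

Step 3
Reactants: 3 4-(benzyloxy)-6-hydroxy-2-methoxybenzene-1,3-dicarbaldehyde
Product: 4 5-(benzyloxy)-2,4-diformyl-3-methoxyphenyl trifluoromethanesulfonate
Conditions: Tf2O (1.2 equiv), pyridine, CH2Cl2, 0 °C
Reagents that add atoms: trifluoromethanesulfonic anhydride, O=S(=O)(OS(=O)(=O)C(F)(F)F)C(F)(F)F
Why: O-sulfonylation of the one remaining phenol turns the oxygen on the future C4a carbon into a leaving group for cross-coupling.

Step 4
Reactants: 4 5-(benzyloxy)-2,4-diformyl-3-methoxyphenyl trifluoromethanesulfonate
Product: 5 4-(benzyloxy)-2-methoxy-6-(prop-1-yn-1-yl)benzene-1,3-dicarbaldehyde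
Conditions: propyne (3 equiv, solution in THF), PdCl2(PPh3)2 (5 mol %), CuI (10 mol %), Et3N, DMF, 50 °C, sealed tube
Reagents that add atoms: propyne, CC#C
Why: Sonogashira coupling of an aryl triflate activated by an ortho and a para formyl group, which brings in the three carbons that become C4 and the acetyl group.

Step 5
Reactants: 5 4-(benzyloxy)-2-methoxy-6-(prop-1-yn-1-yl)benzene-1,3-dicarbaldehyde
Product: 6 4-(benzyloxy)-2-methoxy-6-(2-oxopropyl)benzene-1,3-dicarbaldehyde
Conditions: NaAuCl4·2H2O (2 mol %), H2O (5 equiv), MeCN, rt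
Reagents that add atoms: water, O
Why: carbonyl-assisted alkyne hydration, in which 6-endo attack of the neighbouring formyl oxygen on the gold-activated alkyne and opening of the resulting isochromenylium ion by water should place the ketone on the carbon remote from the ring.

Step 6
Reactants: 6 4-(benzyloxy)-2-methoxy-6-(2-oxopropyl)benzene-1,3-dicarbaldehyde
Product: 8 4-acetyl-6-(benzyloxy)-1,8-dimethoxy-1H-isochromene-7-carbaldehyde (racemic), via enaminone 7 (not isolated)
Conditions: Me2NCH(OMe)2 (1.5 equiv), toluene, 50 °C; concentrate; then MeOH, pyridinium p-toluenesulfonate (1.2 equiv), rt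
Reagents that add atoms: N,N-dimethylformamide dimethyl acetal, COC(OC)N(C)C; methanol, CO
Why: aminomethylenation of the doubly activated benzylic methylene by the amide acetal, then acid-mediated addition–elimination in which the methanol hemiacetal of the neighbouring aldehyde displaces dimethylamine from the aminomethylene carbon (the usual site of enol ether formation in α-formyl ketones), which closes the pyran ring as a vinylogous ester with a methyl acetal at C1.

Step 7
Reactants: 2 4-(benzyloxy)-2-hydroxy-6-methoxybenzaldehyde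
Product: 9 5-(benzyloxy)-2-formyl-3-methoxyphenyl trifluoromethanesulfonate
Conditions: Tf2O (1.2 equiv), pyridine, CH2Cl2, 0 °C
Reagents that add atoms: trifluoromethanesulfonic anhydride, O=S(=O)(OS(=O)(=O)C(F)(F)F)C(F)(F)F
Why: O-sulfonylation of the chelated phenol gives the handle for the alkyne that becomes C4' and C3' of the isoquinoline.

Step 8
Reactants: 9 5-(benzyloxy)-2-formyl-3-methoxyphenyl trifluoromethanesulfonate
Product: 10 4-(benzyloxy)-2-methoxy-6-(prop-1-yn-1-yl)benzaldehyde
Conditions: propyne (3 equiv, solution in THF), PdCl2(PPh3)2 (5 mol %), CuI (10 mol %), Et3N, DMF, 50 °C, sealed tube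
Reagents that add atoms: propyne, CC#C
Why: Sonogashira coupling of an ortho-formyl aryl triflate, a standard entry to 2-alkynylbenzaldehydes.

Step 9
Reactants: 10 4-(benzyloxy)-2-methoxy-6-(prop-1-yn-1-yl)benzaldehyde
Product: 12 6-(benzyloxy)-8-methoxy-3-methylisoquinoline 2-oxide, via oxime 11 (not isolated)
Conditions: NH2OH·HCl (1.5 equiv), NaOAc (1.5 equiv), EtOH, rt; solvent exchange to CH2Cl2; AgOTf (5 mol %), rt
Reagents that add atoms: hydroxylamine hydrochloride, NO.Cl
Why: condensation to the aldoxime and silver-catalysed 6-endo-dig attack of the oxime nitrogen on the alkyne, a standard route to isoquinoline N-oxides, build the pyridine ring and leave nitrogen at the weakly basic oxidation level that step 12 needs.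

Step 10
Reactants: 12 6-(benzyloxy)-8-methoxy-3-methylisoquinoline 2-oxide
Product: 13 6-hydroxy-8-methoxy-3-methylisoquinoline 2-oxide
Conditions: BCl3 (3 equiv), pentamethylbenzene (3 equiv), CH2Cl2, −78 °C; MeOH quench
Reagents that add atoms: none
Why: Lewis acid cleavage of the aryl benzyl ether with a cation scavenger should free the C6' hydroxyl without touching the N–O bond or the C8' methyl ether.

Step 11
Reactants: 13 6-hydroxy-8-methoxy-3-methylisoquinoline 2-oxide
Product: 14 5-bromo-6-hydroxy-8-methoxy-3-methylisoquinoline 2-oxide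
Conditions: NBS (1.0 equiv), MeCN, −20 °C
Reagents that add atoms: N-bromosuccinimide, BrN1C(=O)CCC1=O
Why: electrophilic bromination of this naphthol-like phenol should go to C5', which is ortho to the hydroxyl, para to the methoxy group and the α-position of the bicyclic arene, and so blocks the carbon that would otherwise outrun C7' in step 12.

Step 12
Reactants: 8 4-acetyl-6-(benzyloxy)-1,8-dimethoxy-1H-isochromene-7-carbaldehyde (racemic, 1.2 equiv); 14 5-bromo-6-hydroxy-8-methoxy-3-methylisoquinoline 2-oxide
Product: 17 (1R,3R,4S)-4-acetyl-6-(benzyloxy)-8-methoxy-1,3-[oxy(5-bromo-8-methoxy-3-methyl-2-oxidoisoquinolin-2-ium-6,7-diyl)]isochromane-7-carbaldehyde, via aryl acetal 15 (not isolated), via enol 16 (not isolated)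
Conditions: 3,3'-bis(2,4,6-triisopropylphenyl)-1,1'-binaphthyl-2,2'-diyl N-(trifluoromethylsulfonyl)phosphoramide (C51H57F3NO5PS, 10 mol %, enantiomer chosen for the configuration of 17), 5 Å molecular sieves, CH2Cl2, 0 °C to rt; quench with solid NaHCO3
Reagents that add atoms: none
Why: Proposed new method: the acid exchanges the C1 methoxy group of 8 for the phenol oxygen of 14 through the aromatic 4-acetyl-2-benzopyrylium ion, so that the two C1 epimers of aryl acetal 15 interconvert, and the chiral ion pair then lets isoquinoline C7' attack C3 of the O-protonated vinylogous ester in an intramolecular conjugate Friedel–Crafts reaction, after which enol 16 ketonises; the closest known reaction types are the chiral-Brønsted-acid-catalysed Friedel–Crafts/ketalisation of 2-hydroxychalcones with naphthols to 2,8-dioxabicyclo[3.3.1]nonanes and the catalytic asymmetric oxa-Pictet–Spengler cyclisation, neither of which has used a 1-aryloxy-4-acyl-1H-isochromene as acceptor. The 1,3-dioxine ring closes 6-exo-trig with respect to the C3=C4 bond (6-endo with respect to the O2=C3 oxocarbenium form), and the tether C7'–C6'–O–C1 forces attack on the face of C3 that is cis to the C1–O bond. C1 and C3 are therefore set together and their absolute sense comes from the catalyst in a dynamic kinetic resolution, because once C3 is sp3 the acetal can no longer ionise to an aromatic cation and is fixed. C4 is set by the substrate: proton delivery to enol 16 on the convex face, away from the isoquinoline bridge and its C8' methoxy group, leaves the acetyl group cis to the aryl bridge (4S), and the low temperature and bicarbonate quench are meant to keep this kinetic centre from equilibrating. The step needs attack at C7' and not at the intrinsically more nucleophilic C5', which the C5' bromine secures, attack on C3 and not on C1 of the benzopyrylium ion, which the tether and the C8 methoxy group flanking C1 favour, and a nucleophile that does not neutralise the acid, which the N-oxide secures. The ring A aldehyde, flanked by two alkoxy groups, is too hindered and electron-rich to compete as an electrophile.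

Step 13
Reactants: 17 (1R,3R,4S)-4-acetyl-6-(benzyloxy)-8-methoxy-1,3-[oxy(5-bromo-8-methoxy-3-methyl-2-oxidoisoquinolin-2-ium-6,7-diyl)]isochromane-7-carbaldehyde
Product: 18 (1R,3R,4S)-4-acetyl-6-hydroxy-8-methoxy-1,3-[oxy(8-methoxy-3-methylisoquinoline-6,7-diyl)]isochromane-7-carbaldehyde (CNP0584953.1)
Conditions: H2 (1 atm), 10% Pd/C, NaOAc (1.5 equiv), EtOAc/MeOH, rt
Reagents that add atoms: none
Why: one heterogeneous hydrogenation should remove all three helpers (hydrogenolysis of the benzyl ether and of the aryl C–Br bond, deoxygenation of the N-oxide), while the buffered neutral medium should leave the enolisable C4 centre, the chelated aldehyde and the bicyclic acetal untouched.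

**Compound list**

1 | 2,4-dihydroxy-6-methoxybenzaldehyde | COc1cc(O)cc(O)c1C=O | starting material
2 | 4-(benzyloxy)-2-hydroxy-6-methoxybenzaldehyde | COc1cc(OCc2ccccc2)cc(O)c1C=O | intermediate
3 | 4-(benzyloxy)-6-hydroxy-2-methoxybenzene-1,3-dicarbaldehyde | COc1c(C=O)c(O)cc(OCc2ccccc2)c1C=O | intermediate
4 | 5-(benzyloxy)-2,4-diformyl-3-methoxyphenyl trifluoromethanesulfonate | COc1c(C=O)c(OS(=O)(=O)C(F)(F)F)cc(OCc2ccccc2)c1C=O | intermediate
5 | 4-(benzyloxy)-2-methoxy-6-(prop-1-yn-1-yl)benzene-1,3-dicarbaldehyde | CC#Cc1cc(OCc2ccccc2)c(C=O)c(OC)c1C=O | intermediate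
6 | 4-(benzyloxy)-2-methoxy-6-(2-oxopropyl)benzene-1,3-dicarbaldehyde | CC(=O)Cc1cc(OCc2ccccc2)c(C=O)c(OC)c1C=O | intermediate
7 | 4-(benzyloxy)-6-[(1E)-1-(dimethylamino)-3-oxobut-1-en-2-yl]-2-methoxybenzene-1,3-dicarbaldehyde | CN(C)/C=C(/C(C)=O)c1cc(OCc2ccccc2)c(C=O)c(OC)c1C=O | intermediate (not isolated)
8 | rac-4-acetyl-6-(benzyloxy)-1,8-dimethoxy-1H-isochromene-7-carbaldehyde | COC1OC=C(C(C)=O)c2cc(OCc3ccccc3)c(C=O)c(OC)c21 | intermediate
9 | 5-(benzyloxy)-2-formyl-3-methoxyphenyl trifluoromethanesulfonate | COc1cc(OCc2ccccc2)cc(OS(=O)(=O)C(F)(F)F)c1C=O | intermediate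
10 | 4-(benzyloxy)-2-methoxy-6-(prop-1-yn-1-yl)benzaldehyde | CC#Cc1cc(OCc2ccccc2)cc(OC)c1C=O | intermediate
11 | (E)-4-(benzyloxy)-2-methoxy-6-(prop-1-yn-1-yl)benzaldehyde oxime | CC#Cc1cc(OCc2ccccc2)cc(OC)c1/C=N/O | intermediate (not isolated)
12 | 6-(benzyloxy)-8-methoxy-3-methylisoquinoline 2-oxide | Cc1cc2cc(OCc3ccccc3)cc(OC)c2c[n+]1[O-] | intermediate
13 | 6-hydroxy-8-methoxy-3-methylisoquinoline 2-oxide | Cc1cc2cc(O)cc(OC)c2c[n+]1[O-] | intermediate
14 | 5-bromo-6-hydroxy-8-methoxy-3-methylisoquinoline 2-oxide | Cc1cc2c(Br)c(O)cc(OC)c2c[n+]1[O-] | intermediate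
15 | (1R)-4-acetyl-6-(benzyloxy)-1-[(5-bromo-8-methoxy-3-methyl-2-oxidoisoquinolin-2-ium-6-yl)oxy]-8-methoxy-1H-isochromene-7-carbaldehyde | COc1c(C=O)c(OCc3ccccc3)cc2c1[C@@H](Oc1cc(OC)c3c[n+]([O-])c(C)cc3c1Br)OC=C2C(C)=O | intermediate (not isolated)
16 | (1R,3R,4E)-6-(benzyloxy)-4-(1-hydroxyethylidene)-8-methoxy-1,3-[oxy(5-bromo-8-methoxy-3-methyl-2-oxidoisoquinolin-2-ium-6,7-diyl)]isochromane-7-carbaldehyde (enol; bridge oxygen on C1 and C6', C7' on C3) | COc1c(C=O)c(OCc5ccccc5)cc2c1[C@H]1Oc3c(Br)c4cc(C)[n+]([O-])cc4c(OC)c3[C@H](O1)/C2=C(/O)C | intermediate (not isolated)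
17 | (1R,3R,4S)-4-acetyl-6-(benzyloxy)-8-methoxy-1,3-[oxy(5-bromo-8-methoxy-3-methyl-2-oxidoisoquinolin-2-ium-6,7-diyl)]isochromane-7-carbaldehyde (bridge oxygen on C1 and C6', C7' on C3) | COc1c(C=O)c(OCc5ccccc5)cc2c1[C@H]1Oc3c(Br)c4cc(C)[n+]([O-])cc4c(OC)c3[C@H](O1)[C@H]2C(C)=O | intermediate
18 | (1R,3R,4S)-4-acetyl-6-hydroxy-8-methoxy-1,3-[oxy(8-methoxy-3-methylisoquinoline-6,7-diyl)]isochromane-7-carbaldehyde, CNP0584953.1 (bridge oxygen on C1 and C6', C7' on C3) | COc1c(C=O)c(O)cc2c1[C@H]1Oc3cc4cc(C)ncc4c(OC)c3[C@H](O1)[C@H]2C(C)=O | target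

**Step count and risks**

Total steps: 13. Longest linear sequence: 8 steps (1, 2, 3, 4, 5, 6, 12, 13; the branch 1, 7, 8, 9, 10, 11, 12, 13 is equally long).

Step 12 (proposed new method). What may go wrong: poor discrimination between the two C1 epimers of 15 in the ring closure, so that 17 forms with low enantiomeric purity, or acid-mediated enolisation that erodes C4. Fallback with known chemistry: 8 and 14 are condensed with an achiral acid, diphenyl hydrogen phosphate (PhO)2P(O)OH (20 mol %, CH2Cl2, 5 Å molecular sieves, rt). This is the racemic form of the acid-mediated phenol/oxocarbenium annulation and should give 17 together with the (1S,3S,4R)-enantiomer of 17 F1. The mixture is carried through the conditions of step 13 to 18 and the (1S,3S,4R)-enantiomer of 18 F2. Classical resolution through the basic isoquinoline nitrogen with one enantiomer of O,O'-dibenzoyltartaric acid (crystallisation from EtOH/EtOAc) is then expected to give the hydrogen dibenzoyltartrate salt of 18 F3. Which diastereomeric salt crystallises has to be found by trial, and the enantiomer of the acid is chosen accordingly. Brief treatment with aqueous NaHCO3 returns the route to 18.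

Step 13. What may go wrong: over-reduction of the ortho-hydroxy aldehyde, slow N–O cleavage, or hydrogenolysis of a benzylic acetal C–O bond under hydrogen. Fallback: the three helpers are removed one at a time without hydrogen gas. From 17, bis(pinacolato)diboron (MeCN, 70 °C) deoxygenates the N-oxide to the 5'-bromo O-benzyl isoquinoline F4. Bu3SnH with Pd(PPh3)4 (toluene, 60 °C) replaces bromine by hydrogen to give the O-benzyl ether of 18 F5. BCl3 with pentamethylbenzene (CH2Cl2, −78 °C) cleaves the benzyl ether, which is activated by the neighbouring formyl group, and the route arrives at 18.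

Step 2. What may go wrong: formylation ortho instead of para to the free hydroxyl (attack at C3 of 2), or sluggish reaction of a ring that already carries a formyl group. Fallback: from 2, NBS (MeCN, 0 °C) first brominates the position ortho to the chelated hydroxyl to give 4-(benzyloxy)-3-bromo-2-hydroxy-6-methoxybenzaldehyde F6. Vilsmeier–Haack formylation can then take place only at C5 and gives 4-(benzyloxy)-5-bromo-6-hydroxy-2-methoxybenzene-1,3-dicarbaldehyde F7. Hydrodebromination with Pd(OAc)2, PPh3 and HCO2Na (DMF, 80 °C) returns the route to 3.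

Further compounds
F1 | step 12 | (1S,3S,4R)-enantiomer of 17 | COc1c(C=O)c(OCc5ccccc5)cc2c1[C@@H]1Oc3c(Br)c4cc(C)[n+]([O-])cc4c(OC)c3[C@@H](O1)[C@@H]2C(C)=O
F2 | step 12 | (1S,3S,4R)-enantiomer of 18 | COc1c(C=O)c(O)cc2c1[C@@H]1Oc3cc4cc(C)ncc4c(OC)c3[C@@H](O1)[C@@H]2C(C)=O
F3 | step 12 | hydrogen 2,3-bis(benzoyloxy)butanedioate salt of 18 (single enantiomer of the anion, drawn without its configuration) | COc1c(C=O)c(O)cc2c1[C@H]1Oc3cc4cc(C)[nH+]cc4c(OC)c3[C@H](O1)[C@H]2C(C)=O.OC(=O)C(OC(=O)c1ccccc1)C(OC(=O)c1ccccc1)C([O-])=O
F4 | step 13 | (1R,3R,4S)-4-acetyl-6-(benzyloxy)-8-methoxy-1,3-[oxy(5-bromo-8-methoxy-3-methylisoquinoline-6,7-diyl)]isochromane-7-carbaldehyde | COc1c(C=O)c(OCc5ccccc5)cc2c1[C@H]1Oc3c(Br)c4cc(C)ncc4c(OC)c3[C@H](O1)[C@H]2C(C)=O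
F5 | step 13 | (1R,3R,4S)-4-acetyl-6-(benzyloxy)-8-methoxy-1,3-[oxy(8-methoxy-3-methylisoquinoline-6,7-diyl)]isochromane-7-carbaldehyde | COc1c(C=O)c(OCc5ccccc5)cc2c1[C@H]1Oc3cc4cc(C)ncc4c(OC)c3[C@H](O1)[C@H]2C(C)=O
F6 | step 2 | 4-(benzyloxy)-3-bromo-2-hydroxy-6-methoxybenzaldehyde | COc1cc(OCc2ccccc2)c(Br)c(O)c1C=O
F7 | step 2 | 4-(benzyloxy)-5-bromo-6-hydroxy-2-methoxybenzene-1,3-dicarbaldehyde | COc1c(C=O)c(O)c(Br)c(OCc2ccccc2)c1C=O
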